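The plan builds ring A last, on a finished ring C. It exploits the ring A pattern of C5 hydroxyl, C6 prenyl, C7 oxygen and C8 hydrogen, fused to pyranone ring C along C4a-C8a, which is the imprint of a vinylketene joined to an oxygen-substituted alkyne. In one light-driven operation a 2-diazoacetyl-4-pyranone that already carries silyl-protected rings B and D at its C5 combines with a prenyl-substituted triisopropylsilyl ynol ether. Wolff shift (C8-C8a), ketene-alkyne cycloaddition (C5-C6, C7-C8), four-electron ring opening and six-electron closure (C4a-C5) deliver the whole isoflavone. Both remaining phenol masks are triisopropylsilyl groups, so one fluoride treatment completes the synthesis.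

Key step: step 11

Remarks on the chemistry
- Labels C2 to C8a and primed labels follow isoflavone numbering. Pyranone and chromene intermediates are named with their own locants.
- Assumption: the mask on the ring B phenol is a spectator, and triisopropylsilyl (TIPS) is chosen for it. It survives every step, shields C7 of the chromene during borylation, and leaves together with the C7 silyl group, so no acid meets the prenyl group flanked by two phenols.
- The diazoketone is excited at about 440 nm through its weak long-wavelength band. This avoids ultraviolet light, which would also excite the 4-pyranone (prone to photoisomerisation) and the photochromic ring D.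
- The target has no stereocentre.

Step 1
Reactants: 1 catechol (threefold excess); 2 3-chloro-3-methylbut-1-yne
Product: 3 2-[(2-methylbut-3-yn-2-yl)oxy]phenol
Conditions: K2CO3, KI (cat.), CuI (cat.), acetone, reflux, Ar
Reagents that add atoms: none
Why: Copper-assisted O-alkylation of a phenoxide by a tertiary propargylic chloride is the usual way to aryl 1,1-dimethylpropargyl ethers, and the excess of the cheap, water-extractable diol suppresses double alkylation.

Step 2
Reactants: 3 2-[(2-methylbut-3-yn-2-yl)oxy]phenol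
Product: 4 2,2-dimethyl-2H-chromen-8-ol
Conditions: o-xylene, 140 °C
Reagents that add atoms: none
Why: The aromatic propargyl Claisen rearrangement can reach only the single free ortho carbon, and enolisation, 1,5-hydrogen shift and oxa-6π electrocyclisation then close ring D, so only the 8-hydroxy isomer can form.

Step 3
Reactants: 4 2,2-dimethyl-2H-chromen-8-ol
Product: 5 [(2,2-dimethyl-2H-chromen-8-yl)oxy]triisopropylsilane
Conditions: TIPSCl, imidazole, DMF, rt
Reagents that add atoms: triisopropylsilyl chloride, CC(C)[Si](Cl)(C(C)C)C(C)C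
Why: Imidazole-promoted silylation of a phenol is routine, and the bulky aryl silyl ether tolerates the later aqueous phosphate base and oxidant.

Step 4
Reactants: 5 [(2,2-dimethyl-2H-chromen-8-yl)oxy]triisopropylsilane
Product: 6 2-[2,2-dimethyl-8-(triisopropylsilyloxy)-2H-chromen-6-yl]-4,4,5,5-tetramethyl-1,3,2-dioxaborolane
Conditions: [Ir(OMe)(cod)]2 (1.5 mol%), dtbpy (3 mol%), B2pin2 (1.0 equiv), THF, 65 °C
Reagents that add atoms: bis(pinacolato)diboron, CC1(C)OB(OC1(C)C)B1OC(C)(C)C(C)(C)O1
Why: Iridium-catalysed aromatic C-H borylation (Hartwig-Miyaura type) is sterically governed and takes 1,2,3-trisubstituted arenes at C5, here chromene C6, because C5-H is ortho to C4a, C7-H is ortho to the silyloxy group and both vinylic C-H bonds of ring D have a substituted neighbour.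

Step 5
Reactants: 7 kojic acid
Product: 8 6-(hydroxymethyl)-4-oxo-4H-pyran-3-yl trifluoromethanesulfonate
Conditions: PhNTf2 (1.05 equiv), Et3N (1.1 equiv), DMF, 0 °C to rt
Reagents that add atoms: N-phenylbis(trifluoromethanesulfonimide), O=S(=O)(N(c1ccccc1)S(=O)(=O)C(F)(F)F)C(F)(F)F
Why: In this chemoselective O-sulfonylation the amine ionises only the acidic enolic hydroxyl (pKa near 8), and the mild triflyl donor reacts with that oxyanion while ignoring the neutral primary alcohol.

Step 6
Reactants: 8 6-(hydroxymethyl)-4-oxo-4H-pyran-3-yl trifluoromethanesulfonate; 6 2-[2,2-dimethyl-8-(triisopropylsilyloxy)-2H-chromen-6-yl]-4,4,5,5-tetramethyl-1,3,2-dioxaborolane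
Product: 9 5-[2,2-dimethyl-8-(triisopropylsilyloxy)-2H-chromen-6-yl]-2-(hydroxymethyl)-4H-pyran-4-one
Conditions: Pd(dppf)Cl2 (5 mol%), K3PO4, 1,4-dioxane/H2O (9:1), 60 °C
Reagents that add atoms: none
Why: In this Suzuki-Miyaura coupling the triflate sits on the electron-poor α-carbon of an enone and should add quickly to zerovalent palladium, triflates of kojic acid derivatives being established partners, while the mild phosphate base spares the pyranone and the aryl silyl ether.

Step 7
Reactants: 9 5-[2,2-dimethyl-8-(triisopropylsilyloxy)-2H-chromen-6-yl]-2-(hydroxymethyl)-4H-pyran-4-one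
Product: 10 5-[2,2-dimethyl-8-(triisopropylsilyloxy)-2H-chromen-6-yl]-4-oxo-4H-pyran-2-carboxylic acid
Conditions: TEMPO (20 mol%), PhI(OAc)2 (2.2 equiv), MeCN/H2O (1:1), rt
Reagents that add atoms: water, O
Why: The oxoammonium (TEMPO/PhI(OAc)2) oxidation takes a primary alcohol through the aldehyde hydrate to the acid near neutrality, is known for 2-hydroxymethyl-4-pyranones, leaves the ring D olefin, the silyl ether and the arene alone, and avoids any hydroxide-mediated ester cleavage on the base-sensitive pyranone.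

Step 8
Reactants: 10 5-[2,2-dimethyl-8-(triisopropylsilyloxy)-2H-chromen-6-yl]-4-oxo-4H-pyran-2-carboxylic acid
Product: 12 2-(diazoacetyl)-5-[2,2-dimethyl-8-(triisopropylsilyloxy)-2H-chromen-6-yl]-4H-pyran-4-one, via acid chloride 11 (not isolated)
Conditions: Me2C=C(Cl)NMe2 (1.05 equiv), CH2Cl2, 0 °C; then Me3SiCHN2 (2 equiv), THF/MeCN (1:1), 0 °C
Reagents that add atoms: 1-chloro-N,N,2-trimethylprop-1-en-1-amine (chlorine of 11), CC(C)=C(Cl)N(C)C; (trimethylsilyl)diazomethane, C[Si](C)(C)C=[N+]=[N-]
Why: This is the acylation of a diazoalkane by an acid chloride (first stage of the Arndt-Eistert sequence), in which the chloroenamine makes 11 without liberating HCl, C-acylation and loss of the silyl group to chloride give the primary diazoketone, and the bulky diazoalkane at 0 °C is a poor dipole towards the pyranone C=C bonds.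

Step 9
Reactants: 13 prenyl bromide; 14 ethynylmagnesium bromide (1.5 equiv)
Product: 15 5-methylhex-4-en-1-yne
Conditions: CuBr·SMe2 (5 mol%), THF, 0 °C to rt
Reagents that add atoms: none
Why: Copper-catalysed allylic substitution of an alkynyl Grignard reagent at the unhindered CH2 terminus of a primary allylic bromide is the standard route to 1,4-enynes, and the volatile product is distilled and kept as a stock solution.

Step 10
Reactants: 15 5-methylhex-4-en-1-yne
Product: 18 triisopropyl[(5-methylhex-4-en-1-yn-1-yl)oxy]silane, via lithium acetylide 16 (not isolated), via lithium ynolate 17 (not isolated)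
Conditions: n-BuLi, THF, −78 °C; t-BuOOLi (from t-BuOOH and LiN(SiMe3)2, THF, −78 °C), −78 to 0 °C; TIPSOTf, −78 to 0 °C
Reagents that add atoms: n-butyllithium (lithium of 16 and 17), [Li]CCCC; tert-butyl hydroperoxide, CC(C)(C)OO; triisopropylsilyl trifluoromethanesulfonate, CC(C)[Si](OS(=O)(=O)C(F)(F)F)(C(C)C)C(C)C
Why: Electrophilic oxygenation of a lithium acetylide by lithium tert-butyl peroxide gives the ynolate, which the bulky silyl triflate traps on oxygen in a known general preparation of triisopropylsilyl ynol ethers, and the acetylenic proton is removed much faster than the CH2 between alkyne and alkene, so the skipped enyne should not isomerise.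

Step 11
Reactants: 12 2-(diazoacetyl)-5-[2,2-dimethyl-8-(triisopropylsilyloxy)-2H-chromen-6-yl]-4H-pyran-4-one; 18 triisopropyl[(5-methylhex-4-en-1-yn-1-yl)oxy]silane (2 equiv)
Product: 23 7,3'-bis-O-(triisopropylsilyl)gancaonin H, via pyranylketene 19 (not isolated), via vinylcyclobutenone 20 (not isolated), via dienylketene 21 (not isolated), via cyclohexadienone 22 (not isolated)
Conditions: hν (440 nm LEDs), degassed ClCH2CH2Cl, 20 °C; then 80 °C
Reagents that add atoms: none
Why: Proposed new method: excitation of the weak n-π* band of 12 near 440 nm, where neither the pyranone nor ring D absorbs, expels N2 with a concerted Wolff 1,2-shift of the pyranyl carbon (C8-C8a) and gives ketene 19, whose cumulene is conjugated with the C8a=C4a bond. The electron-rich alkyne 18 attacks the ketene carbonyl carbon through its nucleophilic, prenyl-bearing carbon in a (2+2) cycloaddition (C5-C6 and C7-C8) to give cyclobutenone 20, which on warming opens reversibly by a 4π conrotatory process (C5-C8 breaks) to dienylketene 21. Ring A, the only ring formed, closes by thermal 6π disrotatory electrocyclisation of 21 (C4a-C5), polarity-matched because C4a is the nucleophilic β-carbon of the O1-C8a=C4a enol ether and C5 an electrophilic ketene carbon, and dienone 22, whose C4a-H lies between two carbonyls, enolises at once to the chelated C5 phenol. The closest known reaction type is the photo-Wolff form of the Danheiser benzannulation of vinyl, aryl and heteroaryl diazoketones with siloxyalkynes; a 4-pyranone has not yet served as the 2π partner, and the case for it rests on its low aromatic stabilisation compared with arenes that already take part. The selectivity required is regiochemical: the oxygen-polarised triple bond places prenyl at C6 next to the new hydroxyl and silyloxy at C7, and C4a is the only carbon neighbour of C8a in ring C, the other neighbour being O1. No stereocentre persists, because the stereogenic carbons of 20 and 22 arise as racemates and are erased by ring opening and enolisation.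

Step 12
Reactants: 23 7,3'-bis-O-(triisopropylsilyl)gancaonin H
Product: 24 gancaonin H
Conditions: Bu4NF, AcOH (2.5 equiv each), THF, 0 °C
Reagents that add atoms: none
Why: Fluoride-driven cleavage of both aryl silyl ethers (strong Si-F bond, good phenoxide leaving groups) is fast at 0 °C, and the acetic acid buffer keeps the medium near neutral, so the prenyl group, ring D and the pyranone stay intact and no acid-induced chroman formation can occur.

Compound list
1 | catechol | Oc1ccccc1O | starting material
2 | 3-chloro-3-methylbut-1-yne | CC(C)(Cl)C#C | starting material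
3 | 2-[(2-methylbut-3-yn-2-yl)oxy]phenol | C#CC(C)(C)Oc1ccccc1O | intermediate
4 | 2,2-dimethyl-2H-chromen-8-ol | CC1(C)C=Cc2cccc(O)c2O1 | intermediate
5 | [(2,2-dimethyl-2H-chromen-8-yl)oxy]triisopropylsilane | CC1(C)C=Cc2cccc(O[Si](C(C)C)(C(C)C)C(C)C)c2O1 | intermediate
6 | 2-[2,2-dimethyl-8-(triisopropylsilyloxy)-2H-chromen-6-yl]-4,4,5,5-tetramethyl-1,3,2-dioxaborolane | CC1(C)C=Cc2cc(B3OC(C)(C)C(C)(C)O3)cc(O[Si](C(C)C)(C(C)C)C(C)C)c2O1 | intermediate
7 | kojic acid | OCc1cc(=O)c(O)co1 | starting material
8 | 6-(hydroxymethyl)-4-oxo-4H-pyran-3-yl trifluoromethanesulfonate | OCc1cc(=O)c(OS(=O)(=O)C(F)(F)F)co1 | intermediate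
9 | 5-[2,2-dimethyl-8-(triisopropylsilyloxy)-2H-chromen-6-yl]-2-(hydroxymethyl)-4H-pyran-4-one | OCc1cc(=O)c(-c2cc(O[Si](C(C)C)(C(C)C)C(C)C)c3c(c2)C=CC(C)(C)O3)co1 | intermediate
10 | 5-[2,2-dimethyl-8-(triisopropylsilyloxy)-2H-chromen-6-yl]-4-oxo-4H-pyran-2-carboxylic acid | OC(=O)c1cc(=O)c(-c2cc(O[Si](C(C)C)(C(C)C)C(C)C)c3c(c2)C=CC(C)(C)O3)co1 | intermediate
11 | 5-[2,2-dimethyl-8-(triisopropylsilyloxy)-2H-chromen-6-yl]-4-oxo-4H-pyran-2-carbonyl chloride (not isolated) | ClC(=O)c1cc(=O)c(-c2cc(O[Si](C(C)C)(C(C)C)C(C)C)c3c(c2)C=CC(C)(C)O3)co1 | intermediate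
12 | 2-(diazoacetyl)-5-[2,2-dimethyl-8-(triisopropylsilyloxy)-2H-chromen-6-yl]-4H-pyran-4-one | [N-]=[N+]=CC(=O)c1cc(=O)c(-c2cc(O[Si](C(C)C)(C(C)C)C(C)C)c3c(c2)C=CC(C)(C)O3)co1 | intermediate
13 | prenyl bromide | CC(C)=CCBr | starting material
14 | ethynylmagnesium bromide | C#C[Mg]Br | starting material
15 | 5-methylhex-4-en-1-yne | CC(C)=CCC#C | intermediate
16 | (5-methylhex-4-en-1-yn-1-yl)lithium (not isolated) | [Li]C#CCC=C(C)C | intermediate
17 | lithium 5-methylhex-4-en-1-yn-1-olate (not isolated) | [Li]OC#CCC=C(C)C | intermediate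
18 | triisopropyl[(5-methylhex-4-en-1-yn-1-yl)oxy]silane | CC(C)=CCC#CO[Si](C(C)C)(C(C)C)C(C)C | intermediate
19 | {5-[2,2-dimethyl-8-(triisopropylsilyloxy)-2H-chromen-6-yl]-4-oxo-4H-pyran-2-yl}ketene (not isolated) | O=C=Cc1cc(=O)c(-c2cc(O[Si](C(C)C)(C(C)C)C(C)C)c3c(c2)C=CC(C)(C)O3)co1 | intermediate
20 | racemic 4-(pyranonyl)-2-prenyl-3-(triisopropylsilyloxy)cyclobut-2-en-1-one (not isolated) | CC(C)=CCC1=C(O[Si](C(C)C)(C(C)C)C(C)C)C(C1=O)c1cc(=O)c(-c2cc(O[Si](C(C)C)(C(C)C)C(C)C)c3c(c2)C=CC(C)(C)O3)co1 | intermediate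
21 | dienylketene, pyranonyl group cis to the ketene-bearing carbon (not isolated) | CC(C)=CCC(=C=O)/C(O[Si](C(C)C)(C(C)C)C(C)C)=C\c1cc(=O)c(-c2cc(O[Si](C(C)C)(C(C)C)C(C)C)c3c(c2)C=CC(C)(C)O3)co1 | intermediate
22 | racemic 4a-H cyclohexadienone tautomer of 23 (not isolated) | CC(C)=CCC1=C(O[Si](C(C)C)(C(C)C)C(C)C)C=C2OC=C(c3cc(O[Si](C(C)C)(C(C)C)C(C)C)c4c(c3)C=CC(C)(C)O4)C(=O)C2C1=O | intermediate
23 | 7,3'-bis-O-(triisopropylsilyl)gancaonin H | CC(C)=CCc1c(O[Si](C(C)C)(C(C)C)C(C)C)cc2occ(-c3cc(O[Si](C(C)C)(C(C)C)C(C)C)c4c(c3)C=CC(C)(C)O4)c(=O)c2c1O | intermediate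
24 | gancaonin H | CC(C)=CCc1c(O)cc2occ(-c3cc(O)c4c(c3)C=CC(C)(C)O4)c(=O)c2c1O | target

Total step count: 12
Longest linear sequence: 9 steps (1, 2, 3, 4, 6, 7, 8, 11, 12)

Steps most likely to fail

1. Step 11. Several processes could spoil it.
- Light uptake through the weak long-wavelength band may be slow.
- The ketene may be lost to dimerisation or to acylation of the product phenol before it meets the alkyne.
- A stepwise carbene pathway may add to the olefins.
- The six-electron closure onto the pyranone double bond may lag behind decay of the dienylketene.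

The fallback uses known chemistry, sets out from boronate 6 and returns at 23.
- Commercial 2,4,6-trihydroxyacetophenone is silylated at its only non-chelated hydroxyl (TIPSCl, imidazole, DMF, 0 °C) to 1-[2,6-dihydroxy-4-(triisopropylsilyloxy)phenyl]ethanone F1.
- One of the two equivalent chelated hydroxyls is allylated under Mitsunobu conditions (allyl alcohol, PPh3, DIAD) to 1-[2-(allyloxy)-6-hydroxy-4-(triisopropylsilyloxy)phenyl]ethanone F2.
- Condensation with N,N-dimethylformamide dimethyl acetal gives the enaminone (E)-1-[2-(allyloxy)-6-hydroxy-4-(triisopropylsilyloxy)phenyl]-3-(dimethylamino)prop-2-en-1-one F3.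
- Iodine-induced cyclisation of F3 gives 5-(allyloxy)-3-iodo-7-(triisopropylsilyloxy)-4H-chromen-4-one F4.
- Suzuki-Miyaura coupling of F4 with 6 (Pd(dppf)Cl2, K3PO4, dioxane with little water) gives the 5-O-allyl isoflavone F5.
- An aromatic Claisen rearrangement (N,N-diethylaniline, 190 °C) can deliver the allyl group only to C6, since the other ortho position is C4a, and gives the 6-allyl-5-hydroxy isoflavone F6.
- Cross-metathesis with 2-methylbut-2-ene (second-generation Grubbs catalyst, CH2Cl2, 40 °C) turns allyl into prenyl and gives 23.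

2. Step 4. Borylation or hydroboration at the ring D olefin may compete, and discrimination between chromene C6 and C5 may be incomplete.

The fallback fixes the site with a halogen that is present before ring D is made. It sets out from 2 and returns at 6.
- Commercial 4-bromo-2-methoxyphenol is alkylated with 2 (K2CO3, KI, CuI, acetone) to 4-bromo-2-methoxy-1-[(2-methylbut-3-yn-2-yl)oxy]benzene F7.
- Propargyl Claisen rearrangement (o-xylene, 140 °C) gives 6-bromo-8-methoxy-2,2-dimethyl-2H-chromene F8.
- Thiolate demethylation (NaSEt, DMF, 120 °C), which attacks only the methyl carbon, gives 6-bromo-2,2-dimethyl-2H-chromen-8-ol F9.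
- Silylation (TIPSCl, imidazole) gives [(6-bromo-2,2-dimethyl-2H-chromen-8-yl)oxy]triisopropylsilane F10.
- Miyaura borylation (Pd(dppf)Cl2, KOAc, B2pin2, dioxane, 85 °C) gives 6.

3. Step 8. The diazoalkane may add as a 1,3-dipole to the doubly activated C2=C3 bond of the pyranone, or the diazoketone may be protonated and captured by chloride.

The fallback installs the diazo group by diazo transfer instead of diazoalkane acylation. It sets out from acid chloride 11 and returns at 12.
- Stille acylation (Me4Sn, PdCl2(PPh3)2, toluene, 60 °C) gives the methyl ketone 2-acetyl-5-[2,2-dimethyl-8-(triisopropylsilyloxy)-2H-chromen-6-yl]-4H-pyran-4-one F11.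
- The kinetic enolate of F11 (LiN(SiMe3)2, THF, −78 °C) is acylated with 2,2,2-trifluoroethyl trifluoroacetate to the activated diketone 4,4,4-trifluoro-1-{5-[2,2-dimethyl-8-(triisopropylsilyloxy)-2H-chromen-6-yl]-4-oxo-4H-pyran-2-yl}butane-1,3-dione F12.
- Detrifluoroacetylative diazo transfer (MsN3, Et3N, H2O, MeCN, rt), a method devised for unsaturated diazoketones, gives 12.

Further compounds
F1 | step 11 | 1-[2,6-dihydroxy-4-(triisopropylsilyloxy)phenyl]ethanone | CC(=O)c1c(O)cc(O[Si](C(C)C)(C(C)C)C(C)C)cc1O
F2 | step 11 | 1-[2-(allyloxy)-6-hydroxy-4-(triisopropylsilyloxy)phenyl]ethanone | CC(=O)c1c(O)cc(O[Si](C(C)C)(C(C)C)C(C)C)cc1OCC=C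
F3 | step 11 | (E)-1-[2-(allyloxy)-6-hydroxy-4-(triisopropylsilyloxy)phenyl]-3-(dimethylamino)prop-2-en-1-one | CN(C)/C=C/C(=O)c1c(O)cc(O[Si](C(C)C)(C(C)C)C(C)C)cc1OCC=C
F4 | step 11 | 5-(allyloxy)-3-iodo-7-(triisopropylsilyloxy)-4H-chromen-4-one | C=CCOc1cc(O[Si](C(C)C)(C(C)C)C(C)C)cc2occ(I)c(=O)c12
F5 | step 11 | 5-(allyloxy)-3-[2,2-dimethyl-8-(triisopropylsilyloxy)-2H-chromen-6-yl]-7-(triisopropylsilyloxy)-4H-chromen-4-one | C=CCOc1cc(O[Si](C(C)C)(C(C)C)C(C)C)cc2occ(-c3cc(O[Si](C(C)C)(C(C)C)C(C)C)c4c(c3)C=CC(C)(C)O4)c(=O)c12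
F6 | step 11 | 6-allyl-3-[2,2-dimethyl-8-(triisopropylsilyloxy)-2H-chromen-6-yl]-5-hydroxy-7-(triisopropylsilyloxy)-4H-chromen-4-one | C=CCc1c(O[Si](C(C)C)(C(C)C)C(C)C)cc2occ(-c3cc(O[Si](C(C)C)(C(C)C)C(C)C)c4c(c3)C=CC(C)(C)O4)c(=O)c2c1O
F7 | step 4 | 4-bromo-2-methoxy-1-[(2-methylbut-3-yn-2-yl)oxy]benzene | C#CC(C)(C)Oc1ccc(Br)cc1OC
F8 | step 4 | 6-bromo-8-methoxy-2,2-dimethyl-2H-chromene | CC1(C)C=Cc2cc(Br)cc(OC)c2O1
F9 | step 4 | 6-bromo-2,2-dimethyl-2H-chromen-8-ol | CC1(C)C=Cc2cc(Br)cc(O)c2O1
F10 | step 4 | [(6-bromo-2,2-dimethyl-2H-chromen-8-yl)oxy]triisopropylsilane | CC1(C)C=Cc2cc(Br)cc(O[Si](C(C)C)(C(C)C)C(C)C)c2O1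
F11 | step 8 | 2-acetyl-5-[2,2-dimethyl-8-(triisopropylsilyloxy)-2H-chromen-6-yl]-4H-pyran-4-one | CC(=O)c1cc(=O)c(-c2cc(O[Si](C(C)C)(C(C)C)C(C)C)c3c(c2)C=CC(C)(C)O3)co1
F12 | step 8 | 4,4,4-trifluoro-1-{5-[2,2-dimethyl-8-(triisopropylsilyloxy)-2H-chromen-6-yl]-4-oxo-4H-pyran-2-yl}butane-1,3-dione | O=C(CC(=O)C(F)(F)F)c1cc(=O)c(-c2cc(O[Si](C(C)C)(C(C)C)C(C)C)c3c(c2)C=CC(C)(C)O3)co1
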